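## Structural features

The target is a diaryl ether without any stereocentre: two benzene rings joined by one oxygen that links C5 of ring A to C1' of ring B. Ring A is a 1,3,5-trioxygenated ring carrying a hydrogen sulfate at C1, a free hydroxyl at C3 and the ether oxygen at C5. Ring B is 1',2',4',6'-tetraoxygenated: the ether oxygen at C1', free hydroxyls at C2' and C6' on both sides of it, and the second hydrogen sulfate at C4', para to the ether. The aryl O–SO3H groups are the fragile part; they solvolyse under acid and rule out Lewis-acidic or strongly acidic deprotection once in place, and the free polyphenol is easily oxidised in air. The first difficulty is the C1'–O bond, which sits on a carbon flanked by two oxygens on an electron-rich ring, poor for both copper-mediated coupling and direct substitution. The second is sorting five oxygens into two sulfates and three free hydroxyls, including telling apart two positions of ring A that are equivalent in phloroglucinol. The key step exploits C2' and C6' of ring B: carried as formyl groups they make C1' electrophilic enough for fluoride displacement by the ring A phenoxide, and a twofold Baeyer–Villiger oxidation then turns them into the two hydroxyls.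

## Logic of the disconnections

16 to 15: the three benzylic C–O bonds at C3–O, C2'–O and C6'–O are cut. With the sulfates already present, only a neutral deprotection is tolerable, and hydrogenolysis is one. The gain is that all three free hydroxyls of 16 stay masked by one kind of group until the end. The demand is that the sulfate half-esters, held as salts, survive hydrogen over palladium and never meet acid for long.

15 to 14: the two O–S bonds at C1–O and C4'–O are cut. Sulfation does not discriminate among phenols, so exactly these two hydroxyls, and no others, must be free in 14. The gain is a neutral bisphenol that can be purified by ordinary chromatography. The demand is complete twofold sulfation.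

14 to 13: the two acyl C–O bonds of the pivalates are cut. Ester against ether orthogonality lets the sulfation sites be uncovered while the benzyl ethers stay. The demand on the forward step is only that methoxide leaves the ethers alone.

13 to 12 and 7: the two O–CH2 bonds at C2'–O and C6'–O are cut. The hydroxyls created by the key step must be masked with the same group as C3–O so that one final operation frees all three. The forward step must alkylate two phenols under base without moving the pivaloyl groups.

12 to 10 through 11: the C2'–O and C6'–O bonds are traced back to C2'–CHO and C6'–CHO bonds. This replaces two donor substituents by two acceptors, which changes the polarity of C1' from unreactive to electrophilic. The gain is that the hindered ether becomes accessible by uncatalysed substitution. The demand is aryl rather than hydride migration at both formyl groups, and cleavage of the resulting formates without loss of the pivalates.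

10 to 5 and 9: the C1'–O ether bond is cut between the two rings. The two ortho formyl groups stabilise the anionic adduct, so fluoride is a good leaving group here. The gain is two monocyclic fragments of similar size. The forward step needs a phenoxide that substitutes faster than it exchanges acyl groups.

5 to 4, 3, then 1 and 2: the formyl C=O bonds are traced back to benzylic C–H bonds through geminal dibromides, and the pivalate to the free phenol. This reaches a xylenol in which fluorine and oxygen already stand para to each other. The forward steps must brominate only the side chains and hydrolyse without touching the ester or the activated C–F bond.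

9 to 8 and 2, then 8 to 6 and 7: one acyl C–O bond and one benzylic C–O bond are cut, leading back to the symmetrical triol. Both forward steps are statistical mono-functionalisations. The price is paid on the cheapest material in the route and the side fractions can be recycled.

## Other disconnections considered

Alternative 1: The cut is through the C1–C6 and C4–C5 bonds of ring A, so ring A would be assembled from a four-carbon cyclobutenone and the two carbons of an alkyne already attached to the ring B oxygen.
- Forward key step: heating 3-(benzyloxy)cyclobut-2-en-1-one A2 with the ring B ethynyl ether A1 (toluene, about 80–110 °C) would open A2 to a vinylketene. This adds [2+2] to the electron-rich triple bond; the vinylcyclobutenone so formed opens again and closes by 6π electrocyclisation to the phenol A3 after tautomerisation.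
- In its favour: the regiochemistry is written into the mechanism. The ether oxygen ends meta to the new hydroxyl and the benzyloxy carbon meta to both, so ring A appears with its three oxygens already distinguished. No statistical protection of a symmetrical triol is needed, and on this point the alternative is better than the chosen plan. A3 also has its ring A sulfation site free, so only acetal cleavage, sulfation and hydrogenolysis remain, one operation fewer than after 12, again better.
- Against it: the hard C1'–O bond is not addressed. It must already exist in A1, which presupposes a ring B phenol with four oxygens in three protecting states; its two flanking oxygens would most plausibly come from the same formyl-to-hydroxyl logic used here. Making A1 from that hindered phenol and supplying A2 add further steps. An aryl ynol ether is a weaker ketene partner than the alkyl and silyl ynol ethers on which this benzannulation is best established, and the alkoxy vinylketene could dimerise.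
- Comparison: structurally the alternative solves ring A more elegantly and is equally convergent. Mechanistically it relies on a four-stage pericyclic cascade at elevated temperature instead of two ionic steps near room temperature. In step count it would probably be longer overall because both partners are multi-step.

Alternative 2: The cut is through the C1–O bond of ring A and the C4'–O bond of ring B, the two oxygens that carry the sulfates, traced back to C–H bonds of the tris(methoxymethyl)-protected diaryl ether A4.
- Forward key step: A4, B2pin2 and the catalyst formed from [Ir(OMe)(cod)]2 and 4,4'-di-tert-butyl-2,2'-bipyridine would borylate the only C–H bond on each ring without an ortho substituent (C1–H and C4'–H). Aqueous Oxone added to the same flask would convert both C–B bonds to C–OH and give A5.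
- In its favour: the sterically dictated positions coincide with the sulfate positions, and the two hydroxyls appear free exactly where the sulfates belong, so no protecting-group exchange precedes sulfation (better). Ring A comes from a resorcinol derivative instead of a desymmetrised phloroglucinol (better). The route would be the shortest of the four (better step economy).
- Against it: A4 already contains the doubly ortho-substituted ether bond and would need a copper-mediated Ullmann-type coupling of a 2,6-dioxygenated phenol with no activating group, which is exactly the bond that the formyl groups make easy in the chosen plan. The acetal oxygens might divert some borylation to ortho positions. The endgame must remove three acetals with acid after the sulfates are in place, the very condition under which aryl sulfates solvolyse, whereas the chosen plan ends with neutral hydrogenolysis.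
- Comparison: mechanistically the borylation–oxidation is as well founded as the peracid oxidation (equal). Step economy favours the alternative; ether-bond formation and endgame safety favour the chosen plan.

Alternative 3: The cut is through the C1'–C2' bond of ring B, which opens ring B to a polyketide-type chain stored as the 2-pyrone A6, whose aryloxymethyl group carries ring A.
- Forward key step: Mg(OMe)2 in methanol would open the lactone to a methyl ester. The magnesium enolate at the aryloxy-substituted methylene would then attack that ester in a Claisen (Dieckmann-type) condensation and, after enolisation, give the diol A7.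
- In its favour: the ether oxygen is attached to an sp3 carbon by simple O-alkylation before ring B exists, so no aryl–oxygen bond has to be made at a hindered carbon; on this point it is better than the chosen plan. The oxygen pattern of ring B follows from the carbonyl pattern of the chain. A7 is the direct counterpart of 12, so the endgame has the same length (equal).
- Against it: the closure needs carbanion formation at the least acidic enolisable position. It competes with reclosure to the pyrone and with exchange of the acetal-protected oxygen at C4 of the pyrone by methoxide. Ring A still needs the same twofold statistical protection (equal), and A6 needs several steps from a 6-methylpyrone.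
- Comparison: structurally it avoids the diaryl ether problem altogether. Mechanistically it trades a predictable substitution–oxidation pair for carbanion chemistry with regiochemical ambiguity. In step count it is roughly equal to the chosen plan.

Key step: step 7

Assumption: the aryl sulfate half-esters are drawn throughout in the acid form of the target; in the flask they are handled as sodium salts, and the acid form is released only at the end of the last step by cold proton exchange.

## Route

Step 1
Reactants: 1 4-fluoro-3,5-dimethylphenol; 2 pivaloyl chloride
Product: 3 4-fluoro-3,5-dimethylphenyl pivalate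
Conditions: PivCl (1.1 equiv), Et3N (1.3 equiv), DMAP (5 mol%), CH2Cl2, 0 °C→rt
Reagents that add atoms: pivaloyl chloride, CC(C)(C)C(Cl)=O
Why: DMAP-catalysed O-acylation (nucleophilic acyl substitution) of the only hydroxyl; the pivalate tolerates radical bromination, silver-assisted hydrolysis and peracid, and later marks C4'–O as a sulfation site.

Step 2
Reactants: 3 4-fluoro-3,5-dimethylphenyl pivalate
Product: 4 3,5-bis(dibromomethyl)-4-fluorophenyl pivalate
Conditions: NBS (4.5 equiv), AIBN (10 mol%), PhCF3, reflux, visible light
Reagents that add atoms: N-bromosuccinimide, O=C1CCC(=O)N1Br
Why: Wohl–Ziegler radical bromination; each benzylic carbon should take two bromines and then stop because a third abstraction is sterically and electronically disfavoured, while the acyloxy group and fluorine keep the ring unreactive toward ionic bromination in a non-polar medium.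

Step 3
Reactants: 4 3,5-bis(dibromomethyl)-4-fluorophenyl pivalate
Product: 5 4-fluoro-3,5-diformylphenyl pivalate
Conditions: AgNO3 (4.4 equiv), acetone–H2O (4:1), 50 °C, dark
Reagents that add atoms: water, O
Why: Silver-assisted hydrolysis of geminal dibromides (ionisation, capture by water, loss of HBr) under non-basic conditions, so that neither the pivalate nor the C–F bond, now activated by two ortho formyl groups, meets a strong nucleophile.

Step 4
Reactants: 6 phloroglucinol (benzene-1,3,5-triol); 7 benzyl bromide
Product: 8 5-(benzyloxy)benzene-1,3-diol
Conditions: 6 (3 equiv), BnBr (1 equiv), K2CO3 (1.1 equiv), DMF, 0 °C→rt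
Reagents that add atoms: benzyl bromide, BrCc1ccccc1
Why: Williamson O-alkylation of the mono-phenoxide; a threefold excess of the cheap triol biases the statistical outcome toward the monoether, the polar aprotic solvent favours O- over C-benzylation, and unreacted triol is removed by aqueous extraction.

Step 5
Reactants: 8 5-(benzyloxy)benzene-1,3-diol; 2 pivaloyl chloride
Product: 9 3-(benzyloxy)-5-hydroxyphenyl pivalate
Conditions: PivCl (1.0 equiv, slow addition), pyridine (2 equiv), CH2Cl2, −20 °C→0 °C
Reagents that add atoms: pivaloyl chloride, CC(C)(C)C(Cl)=O
Why: Statistical mono-O-acylation of a symmetrical diol with one equivalent of acyl chloride at low temperature; diol, monoester and diester differ strongly in polarity, and both side fractions can be recycled, the diester by methanolysis.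

Step 6
Reactants: 5 4-fluoro-3,5-diformylphenyl pivalate; 9 3-(benzyloxy)-5-hydroxyphenyl pivalate
Product: 10 2-[3-(benzyloxy)-5-(pivaloyloxy)phenoxy]-5-(pivaloyloxy)benzene-1,3-dicarbaldehyde
Conditions: Cs2CO3 (1.1 equiv, added last), MeCN, 0 °C→rt
Reagents that add atoms: none
Why: Nucleophilic aromatic substitution by addition–elimination: the fluoride sits between two ortho formyl groups that stabilise the Meisenheimer adduct, so the phenoxide should substitute at or below room temperature, faster than it can exchange acyl groups with the hindered pivalates.

Step 7
Reactants: 10 2-[3-(benzyloxy)-5-(pivaloyloxy)phenoxy]-5-(pivaloyloxy)benzene-1,3-dicarbaldehyde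
Product: 12 2-[3-(benzyloxy)-5-(pivaloyloxy)phenoxy]-5-(pivaloyloxy)benzene-1,3-diol, via bis(formate) ester 11 (not isolated)
Conditions: mCPBA (3 equiv), CH2Cl2, 0 °C→rt; aq. Na2S2O3/NaHCO3 wash; then KHCO3 (0.2 equiv), MeOH, 0 °C
Reagents that add atoms: 3-chloroperoxybenzoic acid, O=C(OO)c1cccc(Cl)c1
Why: This is a Baeyer–Villiger (Dakin-type) oxidation carried out twice in one flask: the peracid adds to each formyl carbon to give a Criegee adduct, and the ring carbon (C2', then C6') shifts from carbon to the proximal peroxide oxygen as 3-chlorobenzoate leaves, creating the C2'–O and C6'–O bonds as the aryl formates 11. The closest known reaction type is the peracid oxidation of ortho- and para-alkoxy- or aryloxybenzaldehydes to aryl formates; its use at two formyl groups flanking one diaryl ether oxygen applies that chemistry to a new substrate. No ring is closed and no stereocentre is formed. The first selectivity needed is aryl over hydride migration at both formyl groups; it is secured by the lone pair of the ether oxygen, which is ortho to both migrating carbons and stabilises the electron-deficient migrating terminus, while the formyl groups are meta to each other and so do not oppose this donation by resonance. The second is chemoselectivity for the formyl groups over the oxygenated ring A, which its acyloxy substituent and its attachment to an electron-poor aryl oxygen make a poor partner for electrophilic oxygen transfer. In the second operation the unhindered formates are transesterified by methanol under catalytic weak base at 0 °C, whereas the tert-butyl esters are too hindered to react, so the two new hydroxyls appear free and C4'–O stays marked. The same formyl groups served before this step as the activating groups for the fluoride displacement, so each performs two tasks.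

Step 8
Reactants: 12 2-[3-(benzyloxy)-5-(pivaloyloxy)phenoxy]-5-(pivaloyloxy)benzene-1,3-diol; 7 benzyl bromide
Product: 13 3,5-bis(benzyloxy)-4-[3-(benzyloxy)-5-(pivaloyloxy)phenoxy]phenyl pivalate
Conditions: BnBr (2.4 equiv), K2CO3 (3 equiv), acetone, rt→40 °C
Reagents that add atoms: benzyl bromide, BrCc1ccccc1
Why: Williamson benzylation of the two equivalent phenols with a mild carbonate base; the tert-butyl esters are hindered enough to resist phenoxide-mediated acyl transfer at this temperature, and the new ethers match the one on ring A so that all three fall together in the last step.

Step 9
Reactants: 13 3,5-bis(benzyloxy)-4-[3-(benzyloxy)-5-(pivaloyloxy)phenoxy]phenyl pivalate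
Product: 14 3-(benzyloxy)-5-[2,6-bis(benzyloxy)-4-hydroxyphenoxy]phenol
Conditions: NaOMe (3 equiv), MeOH–THF (1:1), 0 °C→rt; AcOH quench
Reagents that add atoms: none
Why: Transesterification (methanolysis) of both aryl pivalates by methoxide; benzyl and diaryl ethers are inert, and the two phenols set free are exactly the future sulfate positions C1 and C4'.

Step 10
Reactants: 14 3-(benzyloxy)-5-[2,6-bis(benzyloxy)-4-hydroxyphenoxy]phenol
Product: 15 3-(benzyloxy)-5-[2,6-bis(benzyloxy)-4-(sulfooxy)phenoxy]phenyl hydrogen sulfate
Conditions: SO3·pyridine (6 equiv), pyridine, 50 °C; then aq. NaHCO3, reversed-phase chromatography (disodium salt)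
Reagents that add atoms: sulfur trioxide–pyridine complex, [O-]S(=O)(=O)[n+]1ccccc1
Why: O-sulfation of phenols by sulfur trioxide transfer from the pyridine complex; both hydroxyls are unhindered, and the basic aqueous work-up should deliver the stable disodium salt.

Step 11
Reactants: 15 3-(benzyloxy)-5-[2,6-bis(benzyloxy)-4-(sulfooxy)phenoxy]phenyl hydrogen sulfate
Product: 16 3-[2,6-dihydroxy-4-(sulfooxy)phenoxy]-5-hydroxyphenyl hydrogen sulfate (CNP0460023.0)
Conditions: H2 (1 atm), 10% Pd/C, MeOH–H2O (9:1), rt; filter; then sulfonic acid resin (H+ form), H2O, 0 °C; freeze-dry
Reagents that add atoms: none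
Why: Heterogeneous catalytic hydrogenolysis of the three benzylic C–O bonds over palladium on carbon under neutral conditions, to which aryl sulfate salts are inert; a brief cold pass through the acid resin then exchanges sodium for protons.

## Compound list

1 | 4-fluoro-3,5-dimethylphenol | Cc1cc(O)cc(C)c1F | starting material
2 | pivaloyl chloride | CC(C)(C)C(Cl)=O | starting material
3 | 4-fluoro-3,5-dimethylphenyl pivalate | Cc1cc(OC(=O)C(C)(C)C)cc(C)c1F | intermediate
4 | 3,5-bis(dibromomethyl)-4-fluorophenyl pivalate | BrC(Br)c1cc(OC(=O)C(C)(C)C)cc(C(Br)Br)c1F | intermediate
5 | 4-fluoro-3,5-diformylphenyl pivalate | O=Cc1cc(OC(=O)C(C)(C)C)cc(C=O)c1F | intermediate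
6 | phloroglucinol (benzene-1,3,5-triol) | Oc1cc(O)cc(O)c1 | starting material
7 | benzyl bromide | BrCc1ccccc1 | starting material
8 | 5-(benzyloxy)benzene-1,3-diol | Oc1cc(O)cc(OCc2ccccc2)c1 | intermediate
9 | 3-(benzyloxy)-5-hydroxyphenyl pivalate | CC(C)(C)C(=O)Oc1cc(O)cc(OCc2ccccc2)c1 | intermediate
10 | 2-[3-(benzyloxy)-5-(pivaloyloxy)phenoxy]-5-(pivaloyloxy)benzene-1,3-dicarbaldehyde | CC(C)(C)C(=O)Oc1cc(C=O)c(Oc2cc(OCc3ccccc3)cc(OC(=O)C(C)(C)C)c2)c(C=O)c1 | intermediate
11 | 4-[3-(benzyloxy)-5-(pivaloyloxy)phenoxy]-3,5-bis(formyloxy)phenyl pivalate | CC(C)(C)C(=O)Oc1cc(OC=O)c(Oc2cc(OCc3ccccc3)cc(OC(=O)C(C)(C)C)c2)c(OC=O)c1 | intermediate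
12 | 2-[3-(benzyloxy)-5-(pivaloyloxy)phenoxy]-5-(pivaloyloxy)benzene-1,3-diol | CC(C)(C)C(=O)Oc1cc(O)c(Oc2cc(OCc3ccccc3)cc(OC(=O)C(C)(C)C)c2)c(O)c1 | intermediate
13 | 3,5-bis(benzyloxy)-4-[3-(benzyloxy)-5-(pivaloyloxy)phenoxy]phenyl pivalate | CC(C)(C)C(=O)Oc1cc(OCc2ccccc2)c(Oc2cc(OCc3ccccc3)cc(OC(=O)C(C)(C)C)c2)c(OCc2ccccc2)c1 | intermediate
14 | 3-(benzyloxy)-5-[2,6-bis(benzyloxy)-4-hydroxyphenoxy]phenol | Oc1cc(OCc2ccccc2)cc(Oc2c(OCc3ccccc3)cc(O)cc2OCc2ccccc2)c1 | intermediate
15 | 3-(benzyloxy)-5-[2,6-bis(benzyloxy)-4-(sulfooxy)phenoxy]phenyl hydrogen sulfate | O=S(=O)(O)Oc1cc(OCc2ccccc2)cc(Oc2c(OCc3ccccc3)cc(OS(=O)(=O)O)cc2OCc2ccccc2)c1 | intermediate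
16 | 3-[2,6-dihydroxy-4-(sulfooxy)phenoxy]-5-hydroxyphenyl hydrogen sulfate | O=S(=O)(O)Oc1cc(O)cc(Oc2c(O)cc(OS(=O)(=O)O)cc2O)c1 | target

## Step count and least certain steps

Total step count: 11. Longest linear sequence: 9 steps (steps 1–3 and 6–11, from 1); the ring A branch (steps 4 and 5) joins at step 6.

Step 7 (key step).
- Risk: hydride migration may compete with aryl migration in one or both Criegee adducts. Ring B carries a second formyl group and an acyloxy group, both inductively withdrawing, which lowers the migratory aptitude of C2' and C6'; this would stall the sequence at the carboxylic acid oxidation level.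
- Fallback: setting out from 10, methylmagnesium bromide at −78 °C in THF should add to both aldehydes faster than to the hindered esters and give 4-[3-(benzyloxy)-5-(pivaloyloxy)phenoxy]-3,5-bis(1-hydroxyethyl)phenyl pivalate F1 as a diastereomer mixture of no consequence. Oxidation with the periodinane DMP gives 3,5-diacetyl-4-[3-(benzyloxy)-5-(pivaloyloxy)phenoxy]phenyl pivalate F2. Baeyer–Villiger oxidation of these aryl methyl ketones (mCPBA, catalytic trifluoroacetic acid) has only aryl against methyl migration to decide, which favours aryl, and gives 3,5-diacetoxy-4-[3-(benzyloxy)-5-(pivaloyloxy)phenoxy]phenyl pivalate F3. Selective cleavage of the aryl acetates with NH4OAc in aqueous methanol returns to the route at 12.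

Step 6.
- Risk: acyl transfer from a pivalate to the phenoxide, either self-exchange of 9 or attack on the activated ester of 5, may compete with substitution and scramble the protecting pattern.
- Fallback: setting out from 5 and 8, the diol 8 is used in threefold excess as its mono-phenoxide (K2CO3, DMF, 0 °C), so the nucleophile carries no ester at all. This gives 4-[3-(benzyloxy)-5-hydroxyphenoxy]-3,5-diformylphenyl pivalate F4. Acylation of its remaining phenol with pivaloyl chloride and pyridine returns to the route at 10.

Step 4.
- Risk: C-benzylation of the ambident triol anion and over-alkylation to di- and triethers would lower throughput and complicate separation.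
- Fallback: setting out from 6, the triol is first mono-acylated with one equivalent of 2 and pyridine to 3,5-dihydroxyphenyl pivalate F5. This is then mono-benzylated under Mitsunobu conditions (benzyl alcohol, PPh3, diisopropyl azodicarboxylate, THF, 0 °C), where no free phenoxide exists and alkylation occurs on oxygen only. The fallback returns to the route at 9 and replaces steps 4 and 5.

Step 2.
- Risk: the fourfold bromination may stall before the last bromine is introduced, or ionic bromination of the ring may intervene once HBr and bromine accumulate, giving mixtures that carry through the hydrolysis.
- Fallback: setting out from 3, only one bromine per methyl group is introduced (NBS, 2.1 equiv, light) to give 3,5-bis(bromomethyl)-4-fluorophenyl pivalate F6. Both bromomethyl groups are then oxidised with N-methylmorpholine N-oxide in MeCN at rt (O-alkylation of the N-oxide, then elimination), returning to the route at 5 without a hydrolysis.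

Step 11.
- Risk: sulfate may be lost by acid-catalysed solvolysis during the threefold hydrogenolysis or the proton exchange, and debenzylation may be slowed by sulfur-containing species on the catalyst.
- Fallback: setting out from 14, both phenols are converted with 2,2,2-trichloroethyl chlorosulfate, Et3N and DMAP into the neutral, chromatographable diester 3-(benzyloxy)-5-[2,6-bis(benzyloxy)-4-{[(2,2,2-trichloroethoxy)sulfonyl]oxy}phenoxy]phenyl 2,2,2-trichloroethyl sulfate F7. One treatment with 10% Pd/C and HCO2NH4 in methanol, buffered throughout, should remove the trichloroethyl groups reductively and the benzyl groups by transfer hydrogenolysis. After the same cold proton exchange it returns to the route at 16 and replaces steps 10 and 11.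

## Further compounds

F1 | step 7 | 4-[3-(benzyloxy)-5-(pivaloyloxy)phenoxy]-3,5-bis(1-hydroxyethyl)phenyl pivalate (diastereomer mixture) | CC(O)c1cc(OC(=O)C(C)(C)C)cc(C(C)O)c1Oc1cc(OCc2ccccc2)cc(OC(=O)C(C)(C)C)c1
F2 | step 7 | 3,5-diacetyl-4-[3-(benzyloxy)-5-(pivaloyloxy)phenoxy]phenyl pivalate | CC(=O)c1cc(OC(=O)C(C)(C)C)cc(C(C)=O)c1Oc1cc(OCc2ccccc2)cc(OC(=O)C(C)(C)C)c1
F3 | step 7 | 3,5-diacetoxy-4-[3-(benzyloxy)-5-(pivaloyloxy)phenoxy]phenyl pivalate | CC(=O)Oc1cc(OC(=O)C(C)(C)C)cc(OC(C)=O)c1Oc1cc(OCc2ccccc2)cc(OC(=O)C(C)(C)C)c1
F4 | step 6 | 4-[3-(benzyloxy)-5-hydroxyphenoxy]-3,5-diformylphenyl pivalate | CC(C)(C)C(=O)Oc1cc(C=O)c(Oc2cc(O)cc(OCc3ccccc3)c2)c(C=O)c1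
F5 | step 4 | 3,5-dihydroxyphenyl pivalate | CC(C)(C)C(=O)Oc1cc(O)cc(O)c1
F6 | step 2 | 3,5-bis(bromomethyl)-4-fluorophenyl pivalate | BrCc1cc(OC(=O)C(C)(C)C)cc(CBr)c1F
F7 | step 11 | 3-(benzyloxy)-5-[2,6-bis(benzyloxy)-4-{[(2,2,2-trichloroethoxy)sulfonyl]oxy}phenoxy]phenyl 2,2,2-trichloroethyl sulfate | ClC(Cl)(Cl)COS(=O)(=O)Oc1cc(OCc2ccccc2)cc(Oc2c(OCc3ccccc3)cc(OS(=O)(=O)OCC(Cl)(Cl)Cl)cc2OCc2ccccc2)c1
A1 | alternative 1 | 1,3-bis(benzyloxy)-2-(ethynyloxy)-5-(methoxymethoxy)benzene | C#COc1c(OCc2ccccc2)cc(OCOC)cc1OCc1ccccc1
A2 | alternative 1 | 3-(benzyloxy)cyclobut-2-en-1-one | O=C1CC(OCc2ccccc2)=C1
A3 | alternative 1 | 3-(benzyloxy)-5-[2,6-bis(benzyloxy)-4-(methoxymethoxy)phenoxy]phenol | Oc1cc(OCc2ccccc2)cc(Oc2c(OCc3ccccc3)cc(OCOC)cc2OCc2ccccc2)c1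
A4 | alternative 2 | 1,3-bis(methoxymethoxy)-2-[3-(methoxymethoxy)phenoxy]benzene | COCOc1cccc(Oc2c(OCOC)cccc2OCOC)c1
A5 | alternative 2 | 3-[4-hydroxy-2,6-bis(methoxymethoxy)phenoxy]-5-(methoxymethoxy)phenol | COCOc1cc(O)cc(Oc2c(OCOC)cc(O)cc2OCOC)c1
A6 | alternative 3 | 6-{[3-(benzyloxy)-5-(methoxymethoxy)phenoxy]methyl}-4-(methoxymethoxy)-2H-pyran-2-one | COCOC1=CC(=O)OC(COc2cc(OCOC)cc(OCc3ccccc3)c2)=C1
A7 | alternative 3 | 2-[3-(benzyloxy)-5-(methoxymethoxy)phenoxy]-5-(methoxymethoxy)benzene-1,3-diol | COCOc1cc(O)c(Oc2cc(OCOC)cc(OCc3ccccc3)c2)c(O)c1
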